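## Structural features

Huanglongmycin D (19) is an achiral benzophenone in which a pentasubstituted benzene ring A is joined through a ketone carbonyl to a 2,6-dihydroxyphenyl ring B; the two benzene rings are the only rings. Numbered from the carboxyl-bearing carbon, ring A carries CO2H at C1, the aroyl ketone at C2, OH at C3, acetyl at C4, CH2CO2H at C5 and H at C6. The target has no stereocentre, so no stereocentres stand next to each other; the two carbinol centres that appear in the route are temporary, remote from one another and both end as ketone carbons. Fragile elements are the 2-aroylbenzoic acid (ring–chain tautomerism to a hydroxyphthalide), the acetyl/arylacetic acid pair on C4/C5 (Claisen-type or enol-lactone closure), the oxidation-prone trihydroxybenzophenone and, among the intermediates, a terminal ynoate, a 3-alkynoate and an alkynyl silyl ether. The real difficulty is the regiocontrolled assembly of five different substituents on C1–C5, above all the doubly ortho-substituted diaryl ketone at C2 and the phenol at C3 wedged between two ketone-bearing carbons. The key step exploits this 1,2,3,4-pattern: C1 (carboxyl) and the C2 carbinol carbon can be tied as a phthalide, and the C3 oxygen can be replaced by silicon bound to the oxygen of a 1-hydroxyethyl group on C4 (a benzoxasilole), so that ring A can be closed from three alkynes held in one chain.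

## Logic of the disconnections

**19 from 18.** The three phenolic O–H bonds are replaced by O–CH3 bonds. The free polyphenol is too sensitive for oxidants and bases, so it is released last. The forward step needs a Lewis-acid ether cleavage that tolerates two ketones and two acids; each methoxy group sits ortho to a ketone carbonyl, which favours chelation-assisted cleavage.

**18 from 16 (through 17).** Both ketones are taken back to secondary carbinols, the C1 carboxyl is re-closed with the C2 carbinol oxygen as a lactone, and the acetic acid arm is esterified. Carbinols are what an alkyne trimerization can carry, and the crowded aryl group then rides on sp3 carbon. The forward step must open the lactone before oxidation, oxidise the carboxylate salt (the free hydroxy acid would relactonise), and form the ketones only after the ester has become a carboxylate.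

**16 from 15.** The O–CH3 bond of the C3 ether is cut. The free phenol would not survive the oxidant of the following step. The cap costs one step but no separate deprotection, because it leaves with the other methyl ethers.

**15 from 14.** The C3–O bond is exchanged for a C3–Si bond and the carbinol oxygen on the C4 side chain is tied to the same silicon. Silicon then serves both as masked hydroxyl and as tether. The forward Tamao oxidation has to work on an arylsilane with two ortho substituents and must come before any ketone exists, since an ortho-hydroxyaryl ketone would be open to Dakin oxidation.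

**14 from 13 (key).** Ring A is cut at C1–C2, C3–C4 and C5–C6 into three alkynes in one chain, joined by an ester and a silyl ether. A linear triyne replaces a pentasubstituted arene. The forward step must give one regiochemistry and stay intramolecular; the two three-atom tethers and dilution provide this. Atom-by-atom bookkeeping of 13 and 14 confirms that the ynoate supplies C6/C1, the central silylalkyne C2/C3 and the hexynoate alkyne C4/C5.

**13 from 9 and 12.** The Si–O bond, the most labile bond of the precursor, is formed last. The forward step must avoid bases and nucleophilic amines, which would add alcohols to the terminal ynoate or isomerise the 3-alkynoate to an allenoate. A dehydrogenative Si–H/O–H coupling is therefore chosen, and 13 is used at once.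

**9 from 7 and 8.** The ester C–O bond is cut. Acylating before the silyl ether is made removes the only competing hydroxyl. The forward step must acylate a hindered, ionisable carbinol with a polymerisation-prone acid, hence low temperature and little amine catalyst.

**7 from 3 and 4.** The C(sp)–Si bond is cut. The free hydroxyl prevents direct C-silylation, so both anionic sites are silylated and the O–Si bond alone is hydrolysed. The Si–H bond is kept as the latent leaving group for the later coupling.

**3 from 1 and 2.** The bond between the carbinol carbon and the alkyne is cut, giving an aldehyde and an alkynyl Grignard reagent.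

**12 from 10 and 11.** The C(sp)–CH2 bond is cut. The forward coupling must form the 3-alkynoate without base and in the presence of a free hydroxyl.

## Other disconnections considered

**Alternative 1:** 
- *Cut:* the bonds from C1 and C2 of ring A to their carbon substituents and the lactone C–O bond. Ring A is then bought as the symmetrical bis(silyl triflate) A2, a 1,3-benzdiyne equivalent that already carries the C3 oxygen as OMe.
- *Forward key step:* one equivalent of fluoride unmasks one of the two equivalent arynes; the isocyanide A3 adds to C1, the carbon remote from the methoxy group; the C2 aryl anion is trapped by 1; the alkoxide closes on the nitrilium carbon to give iminophthalide A1, which keeps a silyl triflate at C4/C5 for a second aryne.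
- *In favour:* three components and three bonds in one operation. The crowded aryl group enters at the carbinol level, as in the chosen plan. Distal attack on 3-alkoxyarynes is a dependable bias. No Tamao step is needed for the C3 oxygen, and on this point A1 is better placed than 14.
- *Against:* A2 needs a multistep, regiodefined arene synthesis of its own. Only stoichiometry prevents double activation. The imidate has to be hydrolysed, and the carbinol still has to be oxidised through the same lactone-opening problem (equal to the chosen plan on that point). The acetyl and acetate arms then require a second aryne reaction on a crowded ring carrying electrophilic groups.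
- *Comparison:* both plans tie C1/C2 as a five-membered (imino)lactone. The chosen plan fixes all six ring positions by covalent tethers, whereas this one relies on polar bias in two consecutive aryne steps. After the key step the step counts are comparable; before it the chosen plan should be shorter because ring A is built, not decorated.

**Alternative 2:** 
- *Cut:* the aryl C–O bond of a seven-membered lactone, which in reverse re-joins the C1 carboxyl carbon to ring B and leads to the anthraquinone A5.
- *Forward key step:* the peracid A6 adds to the unchelated C10 carbonyl of A5 and ring B carbon C10a migrates to oxygen, giving the dibenzo[b,e]oxepine-6,11-dione A4.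
- *In favour:* the plan is biomimetic. The C2 ketone is at the right oxidation level from the start, and one oxygen insertion creates both the carboxyl and a ring B oxygen. After the key step only lactone and ester hydrolysis and one demethylation would remain, so in step economy after the key step it is better than the chosen plan.
- *Against:* the selectivity rests on small electronic differences. The C9 carbonyl must stay inert through chelation. The migrating ring B carbon is only meta to the methoxy group, so its preference over the ring A carbon is not assured. The acetyl methyl ketone is intrinsically the more reactive Baeyer–Villiger substrate, and aryl migration there would destroy the acetyl group. The free phenol ring may be oxidised by the strong peracid, and diaryl quinone carbonyls are reluctant substrates.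
- *Comparison:* structurally it hides ring A inside a tricycle whose substituent pattern must itself be assembled. Mechanistically its site- and migration selectivity are matters of degree, where the chosen plan enforces regiochemistry by tethers. It is the shorter plan on paper and the less predictable one.

**Alternative 3:** 
- *Cut:* the C4–acetyl and C5–CH2 bonds.
- *Forward key step:* fluoride turns the silyl triflate A8 into the C4–C5 aryne; the enolate carbon of A9 attacks C5 (remote from the methoxy group); the C4 aryl anion adds to the ketone carbonyl; the benzocyclobutenoxide fragments to give A7, the formal insertion of the aryne into the C2–C3 bond of A9.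
- *In favour:* both carbon arms arrive in one step at their final oxidation level. The regiochemistry for a 3-methoxyaryne is dependable, and for this bond pair it is the equal of tether control. A7 is only ester hydrolysis and demethylation away from 19, which is shorter than the endgame of the chosen plan, and no temporary stereocentres arise.
- *Against:* the burden moves into A8, a pentasubstituted benzophenone that already contains the hindered diaryl ketone and would itself need a long, probably aryne-based, preparation. The aryne carries a ketone and an ester that can trap aryl anion or enolate intermediates. The basic fluoride/enolate medium also endangers the acetyl/acetate pair of A7 through Claisen-type closure.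
- *Comparison:* this plan decorates a preformed ring A and is the better one after the key step. The chosen plan builds ring A with all substituents in one event and should be shorter overall, at the price of later oxidation-level adjustments.

Key step: step 6

Assumption (chemistry): the acetic ester is carried as the ethyl ester, because ethyl diazoacetate is the commercial diazo ester, and 10 is used as the racemate; every chiral intermediate is therefore racemic or a diastereomer mixture (one isomer drawn), which is immaterial because both carbinol carbons become ketone carbons in step 9.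

## Route

Step 1
Reactants: 1 2,6-dimethoxybenzaldehyde; 2 ethynylmagnesium bromide
Product: 3 1-(2,6-dimethoxyphenyl)prop-2-yn-1-ol (racemic)
Conditions: HC≡CMgBr (0.5 M in THF, 1.3 equiv), THF, 0 °C → rt; sat. aq. NH4Cl
Reagents that add atoms: none
Why: Grignard 1,2-addition of an alkynyl nucleophile to a non-enolisable aryl aldehyde; the carbinol centre is formed racemic, which is acceptable because it later becomes the C2 ketone carbon.

Step 2
Reactants: 3 1-(2,6-dimethoxyphenyl)prop-2-yn-1-ol; 4 chlorodiethylsilane
Product: 7 1-(2,6-dimethoxyphenyl)-3-(diethylsilyl)prop-2-yn-1-ol (racemic), via dilithium salt 5 (not isolated), via bis(diethylsilyl) derivative 6 (not isolated)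
Conditions: n-BuLi (2.1 equiv), THF, −78 °C; Et2SiHCl (2.3 equiv), −78 → 0 °C; then 10% aq. citric acid, THF, 0 °C
Reagents that add atoms: none
Why: Double deprotonation (O–H, then C(sp)–H), silylation of both anionic sites and selective hydrolysis of the very labile hydrosilyl ether is the standard way to C-silylate a propargylic alcohol; the alkynyl C–Si and the Si–H bonds are stable to dilute aqueous acid.

Step 3
Reactants: 7 1-(2,6-dimethoxyphenyl)-3-(diethylsilyl)prop-2-yn-1-ol; 8 propiolic acid
Product: 9 1-(2,6-dimethoxyphenyl)-3-(diethylsilyl)prop-2-yn-1-yl prop-2-ynoate (racemic)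
Conditions: propiolic acid (1.5 equiv), DCC (1.5 equiv), DMAP (5 mol%), CH2Cl2, −20 → 0 °C
Reagents that add atoms: none
Why: Steglich-type carbodiimide esterification; low temperature and a small amount of DMAP limit conjugate addition to the ynoate, the Si–H group is inert, and the configuration at the carbinol carbon is untouched.

Step 4
Reactants: 10 but-3-yn-2-ol (racemic); 11 ethyl diazoacetate
Product: 12 ethyl 5-hydroxyhex-3-ynoate (racemic)
Conditions: CuI (5 mol%), MeCN, rt
Reagents that add atoms: none
Why: CuI-catalysed coupling of a terminal alkyne with a diazo ester gives the 3-alkynoate directly at the C(sp)–H bond with loss of N2; the conditions are base-free, so the product is not isomerised to the allenoate, and the free hydroxyl is tolerated.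

Step 5
Reactants: 9 1-(2,6-dimethoxyphenyl)-3-(diethylsilyl)prop-2-yn-1-yl prop-2-ynoate; 12 ethyl 5-hydroxyhex-3-ynoate (1.2 equiv)
Product: 13 1-(2,6-dimethoxyphenyl)-3-{diethyl[(6-ethoxy-6-oxohex-3-yn-2-yl)oxy]silyl}prop-2-yn-1-yl prop-2-ynoate (two racemic diastereomers)
Conditions: [RuCl2(p-cymene)]2 (1 mol%), CH2Cl2, rt, H2 evolution; filtration through Celite, used at once
Reagents that add atoms: none
Why: Ruthenium-catalysed dehydrogenative Si–H/O–H coupling (silane alcoholysis) of an alkynyl hydrosilane with a secondary alcohol forms the Si–O bond with H2 as the only co-product; no base or nucleophilic amine is present, so the terminal ynoate and the 3-alkynoate are spared, and no stereocentre is formed.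

Step 6
Reactants: 13 1-(2,6-dimethoxyphenyl)-3-{diethyl[(6-ethoxy-6-oxohex-3-yn-2-yl)oxy]silyl}prop-2-yn-1-yl prop-2-ynoate
Product: 14 tricyclic phthalide–benzoxasilole: ring A fused at C1–C2 to a γ-lactone [C1–C(=O)–O–CH(2,6-dimethoxyphenyl)–C2] and at C3–C4 to a 1,1-diethyl-3-methyl-1,3-dihydro-2,1-oxasilole [C3–SiEt2–O–CH(CH3)–C4], with CH2CO2Et at C5 and H at C6 (two racemic diastereomers)
Conditions: RhCl(PPh3)3 (10 mol%), degassed PhMe, 80 °C, syringe-pump addition of 13 (final 0.005 M)
Reagents that add atoms: none
Why: RhCl(PPh3)3 loses a phosphine, and monovalent rhodium binds the ester-linked 1,6-diyne of 13 (ynoate and silylalkyne) and couples it oxidatively to a rhodacyclopentadiene of trivalent rhodium, which forms C1–C2 and with it the five-membered lactone ring (metal-templated closure across the three-atom C(=O)–O–CH tether). The third alkyne, held by the three-atom Si–O–CH tether, then inserts into the Rh–C3 bond, forming C3–C4 and closing the five-membered oxasilole ring; reductive elimination forms C5–C6, closes the benzene ring and returns monovalent rhodium. The closest known reaction type is the fully intramolecular (2+2+2) cyclotrimerization of 1,6,11-triynes to 5-6-5 tricyclic arenes with RhCl(PPh3)3, which includes ester tethers and temporary silyl ether tethers. No stereocentre is formed: the two carbinol centres of 13 are not touched, 14 keeps the diastereomer composition of 13, and the symmetrical aryl group creates no axial isomers. The step needs one regiochemistry for three unlike alkynes, which the tethers enforce because the central alkyne can only place its carbons at C2 and C3; it also needs ring closure to outrun intermolecular trimerization, which slow addition to a dilute catalyst solution secures. Aprotic, base-free toluene spares the Si–O bond, the terminal ynoate and the 3-alkynoate, and aromatisation makes the sequence irreversible.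

Step 7
Reactants: 14 tricyclic phthalide–benzoxasilole
Product: 15 ethyl 2-[3-(2,6-dimethoxyphenyl)-4-hydroxy-5-(1-hydroxyethyl)-1-oxo-1,3-dihydroisobenzofuran-6-yl]acetate (two racemic diastereomers)
Conditions: 30% aq. H2O2, KHCO3, KF, THF/EtOH, rt → 40 °C; aq. Na2S2O3
Reagents that add atoms: hydrogen peroxide, OO
Why: Tamao oxidation: hydroperoxide adds to the alkoxy-substituted silicon of the strained oxasilole, the aryl group migrates from Si to O, and hydrolysis of the Si–O bonds frees the C3 phenol and the 1-hydroxyethyl group. Diethyl benzoxasiloles are known substrates under bicarbonate/peroxide, and the oxidation is placed before any ketone exists to exclude Dakin oxidation; any material that lactonises between the C4 carbinol and the C5 ester converges in step 9.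

Step 8
Reactants: 15 ethyl 2-[3-(2,6-dimethoxyphenyl)-4-hydroxy-5-(1-hydroxyethyl)-1-oxo-1,3-dihydroisobenzofuran-6-yl]acetate
Product: 16 ethyl 2-[3-(2,6-dimethoxyphenyl)-5-(1-hydroxyethyl)-4-methoxy-1-oxo-1,3-dihydroisobenzofuran-6-yl]acetate (two racemic diastereomers)
Conditions: MeI, K2CO3, acetone, 50 °C
Reagents that add atoms: iodomethane, CI
Why: Williamson O-methylation of the phenol; carbonate does not deprotonate the aliphatic alcohol, and the ether shields the phenol from KMnO4 in step 9 and leaves with the other methyl ethers in step 10.

Step 9
Reactants: 16 ethyl 2-[3-(2,6-dimethoxyphenyl)-5-(1-hydroxyethyl)-4-methoxy-1-oxo-1,3-dihydroisobenzofuran-6-yl]acetate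
Product: 18 4-acetyl-5-(carboxymethyl)-2-(2,6-dimethoxybenzoyl)-3-methoxybenzoic acid, via ring-opened dipotassium dicarboxylate 17 (not isolated)
Conditions: KOH, H2O/t-BuOH, 50 °C; then KMnO4 (1.4 equiv), 0 °C; NaHSO3; 1 M HCl
Reagents that add atoms: potassium hydroxide, [K+].[OH-]
Why: Saponification opens the phthalide and the ethyl ester to the dicarboxylate, in which the benzhydrol cannot relactonise, and alkaline KMnO4 oxidises both secondary benzylic carbinols to ketones (the classical conversion of 3-arylphthalides into 2-aroylbenzoic acids), erasing both stereocentres. The ketones appear only after the ester has become a carboxylate, so no Claisen-type closure between the acetyl group and the acetate arm is possible.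

Step 10
Reactants: 18 4-acetyl-5-(carboxymethyl)-2-(2,6-dimethoxybenzoyl)-3-methoxybenzoic acid
Product: 19 huanglongmycin D, 4-acetyl-5-(carboxymethyl)-2-(2,6-dihydroxybenzoyl)-3-hydroxybenzoic acid
Conditions: BBr3 (8 equiv), CH2Cl2, −78 °C → rt; H2O, 0 °C
Reagents that add atoms: none
Why: Lewis-acid cleavage of aryl methyl ethers; each methoxy group is ortho to a ketone carbonyl, so boron chelation directs bromide to the methyl groups, and aqueous work-up hydrolyses the aryl borates.

## Compound list

1 | 2,6-dimethoxybenzaldehyde | COc1cccc(OC)c1C=O | starting material
2 | ethynylmagnesium bromide | C#C[Mg]Br | starting material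
3 | 1-(2,6-dimethoxyphenyl)prop-2-yn-1-ol (racemic, one enantiomer drawn) | O[C@@H](c1c(OC)cccc1OC)C#C | intermediate
4 | chlorodiethylsilane | CC[SiH](Cl)CC | starting material
5 | dilithium salt of 3 (lithium alkoxide and lithium acetylide; racemic) | [Li]O[C@@H](c1c(OC)cccc1OC)C#C[Li] | intermediate
6 | {[1-(2,6-dimethoxyphenyl)-3-(diethylsilyl)prop-2-yn-1-yl]oxy}diethylsilane (racemic) | CC[SiH](CC)O[C@@H](c1c(OC)cccc1OC)C#C[SiH](CC)CC | intermediate
7 | 1-(2,6-dimethoxyphenyl)-3-(diethylsilyl)prop-2-yn-1-ol (racemic) | O[C@@H](c1c(OC)cccc1OC)C#C[SiH](CC)CC | intermediate
8 | propiolic acid | C#CC(=O)O | starting material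
9 | 1-(2,6-dimethoxyphenyl)-3-(diethylsilyl)prop-2-yn-1-yl prop-2-ynoate (racemic) | C#CC(=O)O[C@@H](c1c(OC)cccc1OC)C#C[SiH](CC)CC | intermediate
10 | but-3-yn-2-ol (racemic, one enantiomer drawn) | C[C@@H](O)C#C | starting material
11 | ethyl diazoacetate | CCOC(=O)C=[N+]=[N-] | starting material
12 | ethyl 5-hydroxyhex-3-ynoate (racemic) | C[C@@H](O)C#CCC(=O)OCC | intermediate
13 | 1-(2,6-dimethoxyphenyl)-3-{diethyl[(6-ethoxy-6-oxohex-3-yn-2-yl)oxy]silyl}prop-2-yn-1-yl prop-2-ynoate (diastereomer mixture, one isomer drawn) | C#CC(=O)O[C@@H](c1c(OC)cccc1OC)C#C[Si](CC)(CC)O[C@H](C)C#CCC(=O)OCC | intermediate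
14 | tricyclic phthalide–benzoxasilole with 2,6-dimethoxyphenyl on the lactone carbon, SiEt2 and CH(CH3) in the oxasilole, CH2CO2Et at C5 (diastereomer mixture, one isomer drawn) | CCOC(=O)Cc1cc2C(=O)O[C@@H](c3c(OC)cccc3OC)c2c2[Si](CC)(CC)O[C@H](C)c12 | intermediate
15 | ethyl 2-[3-(2,6-dimethoxyphenyl)-4-hydroxy-5-(1-hydroxyethyl)-1-oxo-1,3-dihydroisobenzofuran-6-yl]acetate (diastereomer mixture) | CCOC(=O)Cc1cc2C(=O)O[C@@H](c3c(OC)cccc3OC)c2c(O)c1[C@@H](C)O | intermediate
16 | ethyl 2-[3-(2,6-dimethoxyphenyl)-5-(1-hydroxyethyl)-4-methoxy-1-oxo-1,3-dihydroisobenzofuran-6-yl]acetate (diastereomer mixture) | CCOC(=O)Cc1cc2C(=O)O[C@@H](c3c(OC)cccc3OC)c2c(OC)c1[C@@H](C)O | intermediate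
17 | dipotassium 5-(carboxylatomethyl)-2-[(2,6-dimethoxyphenyl)(hydroxy)methyl]-4-(1-hydroxyethyl)-3-methoxybenzoate (diastereomer mixture) | [K+].[K+].[O-]C(=O)Cc1cc(C([O-])=O)c([C@@H](O)c2c(OC)cccc2OC)c(OC)c1[C@@H](C)O | intermediate
18 | 4-acetyl-5-(carboxymethyl)-2-(2,6-dimethoxybenzoyl)-3-methoxybenzoic acid | CC(=O)c1c(CC(=O)O)cc(C(=O)O)c(C(=O)c2c(OC)cccc2OC)c1OC | intermediate
19 | huanglongmycin D, 4-acetyl-5-(carboxymethyl)-2-(2,6-dihydroxybenzoyl)-3-hydroxybenzoic acid | CC(=O)c1c(CC(=O)O)cc(C(=O)O)c(C(=O)c2c(O)cccc2O)c1O | target

## Step count and least certain steps

Total step count: 10. Longest linear sequence: 9 steps (steps 1, 2, 3, 5, 6, 7, 8, 9, 10 from 1); step 4 is a one-step side branch from 10.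

**Step 6 (key step).** The most likely failure is loss of the diethylsilyl ether tether, by adventitious hydrolysis or at the metal, before the third alkyne has inserted; the reaction then becomes an unselective intermolecular trimerization, aggravated by oligomerisation of the terminal ynoate. The fallback changes the tether to a sturdier one and sets out from 3. The dilithium salt 5 is silylated with chlorodiisopropylsilane to the bis(diisopropylsilyl) compound {[1-(2,6-dimethoxyphenyl)-3-(diisopropylsilyl)prop-2-yn-1-yl]oxy}diisopropylsilane F1, and mild acid releases 1-(2,6-dimethoxyphenyl)-3-(diisopropylsilyl)prop-2-yn-1-ol F2. Esterification as in step 3 gives the propiolate F3, dehydrogenative coupling with 12 as in step 5 gives the diisopropylsilyl-tethered triyne F4, and RhCl(PPh3)3 closes it to the diisopropyl benzoxasilole F5. A more forcing Tamao oxidation (H2O2, KF, KHCO3, THF/EtOH, 60 °C) then comes back to the route at 15; the price is the slower oxidation at the bulkier silicon.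

**Step 5.** The ruthenium silyl/hydride species may hydrosilylate the terminal ynoate in competition with alcoholysis, which would consume the Si–H group without forming the tether. The fallback replaces catalysis by stoichiometric activation of silicon and sets out from 9. NBS (CH2Cl2, −20 °C) converts the Si–H group into the bromosilane 1-(2,6-dimethoxyphenyl)-3-[bromo(diethyl)silyl]prop-2-yn-1-yl prop-2-ynoate F6, which is added without isolation to 12 and 2,6-lutidine (a hindered, non-nucleophilic base) and comes back at 13. The low temperature and the non-polar solvent are meant to keep ring bromination of the dimethoxyarene slow relative to Si–H bromination.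

**Step 9.** Over-oxidation may occur at the benzylic CH2 of the arylacetate or on the electron-rich dimethoxyarene, or the very hindered benzhydrol may be oxidised incompletely. The fallback avoids KMnO4 and sets out from 16. After saponification to 17 and removal of water, MeI in DMF gives the dimethyl ester diol methyl 2-[(2,6-dimethoxyphenyl)(hydroxy)methyl]-4-(1-hydroxyethyl)-3-methoxy-5-(2-methoxy-2-oxoethyl)benzoate F7. This is oxidised at once, before it can relactonise, with DMP (NaHCO3, CH2Cl2) to methyl 4-acetyl-2-(2,6-dimethoxybenzoyl)-3-methoxy-5-(2-methoxy-2-oxoethyl)benzoate F8 (the same compound as A7). Cold LiOH (THF/H2O, 0 °C) then hydrolyses both esters, and the route is rejoined at 18.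

**Step 7.** Protodesilylation at C3 by fluoride and base may compete, or hydroperoxide may fail to reach a silicon shielded by two ortho substituents. The fallback separates ring opening from oxidation and sets out from 14. HF·pyridine (THF, 0 °C) opens the oxasilole to the fluorosilane ethyl 2-{3-(2,6-dimethoxyphenyl)-4-[diethyl(fluoro)silyl]-5-(1-hydroxyethyl)-1-oxo-1,3-dihydroisobenzofuran-6-yl}acetate F9, which is oxidised under the peracid variant of the Tamao oxidation (mCPBA, KHF2, DMF, rt) and comes back at 15.

**Step 3.** The doubly activated carbinol (benzylic to a 2,6-dimethoxyphenyl group and propargylic) may ionise, or its slow acylation may lose out to amine-induced oligomerisation of 8. The fallback reverses the polarity of ester formation and sets out from 7. MsCl/Et3N (CH2Cl2, −20 °C) gives, through the mesylate, the chloride 1-(2,6-dimethoxyphenyl)-3-(diethylsilyl)prop-2-ynyl chloride F10, which is alkylated with HC≡CCO2Cs (from 8 and Cs2CO3, DMF, 0 °C) and comes back at 9; attack at the remote alkyne carbon, which would give an allenyl ester, is the point to watch.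

## Further compounds

F1 | step 6 | {[1-(2,6-dimethoxyphenyl)-3-(diisopropylsilyl)prop-2-yn-1-yl]oxy}diisopropylsilane (racemic) | CC(C)[SiH](C(C)C)O[C@@H](c1c(OC)cccc1OC)C#C[SiH](C(C)C)C(C)C
F2 | step 6 | 1-(2,6-dimethoxyphenyl)-3-(diisopropylsilyl)prop-2-yn-1-ol (racemic) | O[C@@H](c1c(OC)cccc1OC)C#C[SiH](C(C)C)C(C)C
F3 | step 6 | 1-(2,6-dimethoxyphenyl)-3-(diisopropylsilyl)prop-2-yn-1-yl prop-2-ynoate (racemic) | C#CC(=O)O[C@@H](c1c(OC)cccc1OC)C#C[SiH](C(C)C)C(C)C
F4 | step 6 | 1-(2,6-dimethoxyphenyl)-3-{[(6-ethoxy-6-oxohex-3-yn-2-yl)oxy]diisopropylsilyl}prop-2-yn-1-yl prop-2-ynoate (diastereomer mixture) | C#CC(=O)O[C@@H](c1c(OC)cccc1OC)C#C[Si](C(C)C)(C(C)C)O[C@H](C)C#CCC(=O)OCC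
F5 | step 6 | diisopropyl analogue of the tricyclic phthalide–benzoxasilole 14 (diastereomer mixture) | CCOC(=O)Cc1cc2C(=O)O[C@@H](c3c(OC)cccc3OC)c2c2[Si](C(C)C)(C(C)C)O[C@H](C)c12
F6 | step 5 | 1-(2,6-dimethoxyphenyl)-3-[bromo(diethyl)silyl]prop-2-yn-1-yl prop-2-ynoate (racemic) | C#CC(=O)O[C@@H](c1c(OC)cccc1OC)C#C[Si](Br)(CC)CC
F7 | step 9 | methyl 2-[(2,6-dimethoxyphenyl)(hydroxy)methyl]-4-(1-hydroxyethyl)-3-methoxy-5-(2-methoxy-2-oxoethyl)benzoate (diastereomer mixture) | COC(=O)Cc1cc(C(=O)OC)c([C@@H](O)c2c(OC)cccc2OC)c(OC)c1[C@@H](C)O
F8 | step 9 | methyl 4-acetyl-2-(2,6-dimethoxybenzoyl)-3-methoxy-5-(2-methoxy-2-oxoethyl)benzoate | CC(=O)c1c(CC(=O)OC)cc(C(=O)OC)c(C(=O)c2c(OC)cccc2OC)c1OC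
F9 | step 7 | ethyl 2-{3-(2,6-dimethoxyphenyl)-4-[diethyl(fluoro)silyl]-5-(1-hydroxyethyl)-1-oxo-1,3-dihydroisobenzofuran-6-yl}acetate (diastereomer mixture) | CCOC(=O)Cc1cc2C(=O)O[C@@H](c3c(OC)cccc3OC)c2c([Si](F)(CC)CC)c1[C@@H](C)O
F10 | step 3 | 1-(2,6-dimethoxyphenyl)-3-(diethylsilyl)prop-2-ynyl chloride (racemic) | Cl[C@@H](c1c(OC)cccc1OC)C#C[SiH](CC)CC
A1 | alternative 1 | (Z)-1-(tert-butylimino)-3-(2,6-dimethoxyphenyl)-4-methoxy-5-(trimethylsilyl)-1,3-dihydroisobenzofuran-6-yl trifluoromethanesulfonate (racemic, one enantiomer drawn) | COc1c([Si](C)(C)C)c(OS(=O)(=O)C(F)(F)F)cc2/C(=N/C(C)(C)C)O[C@@H](c3c(OC)cccc3OC)c12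
A2 | alternative 1 | 5-methoxy-4,6-bis(trimethylsilyl)-1,3-phenylene bis(trifluoromethanesulfonate) | COc1c([Si](C)(C)C)c(OS(=O)(=O)C(F)(F)F)cc(OS(=O)(=O)C(F)(F)F)c1[Si](C)(C)C
A3 | alternative 1 | tert-butyl isocyanide | CC(C)(C)[N+]#[C-]
A4 | alternative 2 | methyl 2-(9-acetyl-10-hydroxy-1-methoxy-6,11-dioxo-6,11-dihydrodibenzo[b,e]oxepin-8-yl)acetate | CC(=O)c1c(CC(=O)OC)cc2C(=O)Oc3cccc(OC)c3C(=O)c2c1O
A5 | alternative 2 | methyl 2-(2-acetyl-1-hydroxy-8-methoxy-9,10-dioxo-9,10-dihydroanthracen-3-yl)acetate | CC(=O)c1c(CC(=O)OC)cc2C(=O)c3cccc(OC)c3C(=O)c2c1O
A6 | alternative 2 | trifluoroperacetic acid | OOC(=O)C(F)(F)F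
A7 | alternative 3 | methyl 4-acetyl-2-(2,6-dimethoxybenzoyl)-3-methoxy-5-(2-methoxy-2-oxoethyl)benzoate | CC(=O)c1c(CC(=O)OC)cc(C(=O)OC)c(C(=O)c2c(OC)cccc2OC)c1OC
A8 | alternative 3 | methyl 2-(2,6-dimethoxybenzoyl)-3-methoxy-4-(trimethylsilyl)-5-{[(trifluoromethyl)sulfonyl]oxy}benzoate | COC(=O)c1cc(OS(=O)(=O)C(F)(F)F)c([Si](C)(C)C)c(OC)c1C(=O)c1c(OC)cccc1OC
A9 | alternative 3 | methyl acetoacetate | CC(=O)CC(=O)OC
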